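**Plan**
- Retrosynthesis: first the C4–C5 epoxide oxygen and the C8/C10 esters and C1 ketone are removed; then the butenolide is cut at C11–C12 and O6–C12 (C12 = CO) together with C13–OAc, giving a 7-vinylidene-cyclodec-4-en-6-ol; then the ring bond C6–C7, and the chain bonds C2–C3 and C7–C8.
- Forward: (R)-citramalic acid → C8 ynone → γ-lactone → methyl ketone; C2–C3 enolate allylation adds the C3–C6 enal unit; the ten-membered carbocycle closes at C6–C7 (propargylchromium → α-allenol); the five-membered lactone is closed last of the rings; esters, ketone and epoxide follow.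
- Stereochemistry: C10 from the chiral pool; C8 by asymmetric transfer hydrogenation; C6 by ligand-controlled carbonyl addition; C4/C5 from C6 by peripheral epoxidation of the (E)-alkene, whose geometry comes from an E-selective allylic oxidation.
- Enabling feature: the exocyclic allene C7=C11=C13 next to the C6 carbinol of the ten-membered ring. An acyl–metal unit on O6 lies in the plane of the C11=C13 π bond and bonds to C11; the resulting C7–C11–C13 allyl unit takes acetate at C13, which leaves C7=C11 inside the new lactone ring.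

Key step: step 13

Remarks on the chemistry:
- Germacrane numbering is used for all intermediates (ring C1–C10, lactone carbons C11–C13, C14 on C10, C15 on C4).
- C1 is carried as a protected carbinol from step 8 to step 17, because a free C1 ketone would be attacked by C7 (five-membered ring) during the ring closure of step 12. The (1S) epimer expected from chelation control is drawn; the other epimer would converge at step 17.
- Compounds 1, 3 and 10 are assumed to be commercial.

Step 1
Reactants: 1 (R)-citramalic acid
Product: 2 dioxolanone acid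
Conditions: Me2C(OMe)2, TsOH·H2O (cat.), acetone, 25 °C
Reagents that add atoms: 2,2-dimethoxypropane, COC(C)(C)OC
Why: Acid-catalysed transketalisation engages only the α-hydroxy acid (five-membered 1,3-dioxolan-4-one) and leaves the C8 carboxyl free; C10 comes unchanged from the chiral pool.

Step 2
Reactants: 2 dioxolanone acid; 3 tert-butyldimethyl(prop-2-ynyloxy)silane
Product: 5 C8 ynone, via acid chloride 4 (not isolated)
Conditions: (COCl)2, DMF (cat.), CH2Cl2, 0 → 25 °C; then 3, PdCl2(PPh3)2 (2 mol%), CuI (4 mol%), Et3N, THF, 25 °C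
Reagents that add atoms: none
Why: Acid chloride formation and copper/palladium-catalysed acylation of the terminal alkyne (acyl Sonogashira coupling) form the C7–C8 bond under conditions that leave the dioxolanone and the silyl ether intact.

Step 3
Reactants: 5 C8 ynone
Product: 7 hydroxy lactone, via hydroxy dioxolanone 6 (not isolated)
Conditions: RuCl[(S,S)-TsDPEN](p-cymene) (1 mol%), KOH (1 mol%), iPrOH, 25 °C; then TsOH·H2O (5 mol%), PhMe, 40 °C
Reagents that add atoms: none
Why: Noyori asymmetric transfer hydrogenation of the alkynyl ketone with the (S,S)-catalyst should give the (8S)-propargylic alcohol (the alkynyl group takes the place of the aryl group in the usual model), and the new hydroxyl then transacylates the dioxolanone to the γ-lactone with loss of acetone.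

Step 4
Reactants: 7 hydroxy lactone
Product: 8 keto diol
Conditions: MeLi (2.2 equiv), THF, −78 °C; NH4Cl (aq)
Reagents that add atoms: methyllithium, [Li]C
Why: The first equivalent deprotonates the tertiary hydroxyl and the second adds to the lactone; the tetrahedral lithium lactolate is stable at −78 °C, so the methyl ketone (new methyl = C2) is released only on work-up without over-addition.

Step 5
Reactants: 8 keto diol
Product: 9 C8 silyl ether
Conditions: TBSCl, imidazole, DMF, 0 → 25 °C
Reagents that add atoms: tert-butyldimethylsilyl chloride, CC(C)(C)[Si](C)(C)Cl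
Why: Silylation traps the open-chain form at the secondary propargylic C8 hydroxyl, the tertiary C10 hydroxyl and the hemiketal hydroxyl being too hindered for this reagent.

Step 6
Reactants: 10 1,1-diethoxy-3-methylbut-2-ene
Product: 11 (E)-allylic alcohol
Conditions: SeO2 (0.3 equiv), tBuOOH, CH2Cl2, 25 °C
Reagents that add atoms: tert-butyl hydroperoxide, CC(C)(C)OO
Why: Riley allylic oxidation (ene reaction then [2,3]-sigmatropic shift) hydroxylates the (E)-methyl group selectively and so fixes the geometry of the later C4=C5 bond.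

Step 7
Reactants: 11 (E)-allylic alcohol
Product: 12 (E)-allylic bromide
Conditions: CBr4, PPh3, 2,6-lutidine, CH2Cl2, 0 °C
Reagents that add atoms: carbon tetrabromide, BrC(Br)(Br)Br
Why: Appel bromination displaces the primary oxyphosphonium ion by SN2 with retention of alkene geometry, and lutidine protects the acetal from adventitious HBr.

Step 8
Reactants: 9 C8 silyl ether; 12 (E)-allylic bromide
Product: 14 C1/C10 diol, via lithium keto alkoxide 13 (not isolated)
Conditions: LDA (2.3 equiv), THF, −78 °C; 12, DMPU, −78 → −30 °C; then LiBH4, −30 → 0 °C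
Reagents that add atoms: none
Why: The alkoxide/enolate dianion (enolisation is possible only toward the methyl group because C10 is quaternary) is C-allylated at the primary allylic bromide to form C2–C3, and the lithium α-alkoxy ketone is then reduced in the same pot under chelation control (Cram chelate, hydride anti to the C9 branch) to the (1S)-carbinol that masks C1.

Step 9
Reactants: 14 C1/C10 diol
Product: 15 acetonide
Conditions: Me2C(OEt)2, PPTS (cat.), CH2Cl2, 25 °C
Reagents that add atoms: 2,2-diethoxypropane, CCOC(C)(C)OCC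
Why: Acid-catalysed transketalisation closes the 1,3-dioxolane on the vicinal diol, while the diethyl acetal can only exchange ethanol for ethanol.

Step 10
Reactants: 15 acetonide
Product: 16 hydroxy enal
Conditions: AcOH/THF/H2O (3:1:1), 25 °C
Reagents that add atoms: water, O
Why: Mild aqueous acid hydrolyses the allylic acetal to the (E)-enal and cleaves the primary propargylic silyl ether, whereas the secondary silyl ether and the dioxolane should survive at room temperature.

Step 11
Reactants: 16 hydroxy enal
Product: 18 bromo enal, via mesylate 17 (not isolated)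
Conditions: MsCl, Et3N, CH2Cl2, −20 °C; then LiBr, THF, 0 → 25 °C
Reagents that add atoms: lithium bromide, [Li+].[Br-]
Why: Mesylation of the primary propargylic alcohol and SN2 displacement by bromide give the propargylic bromide without touching the enal, which phosphine/tetrahalomethane conditions would endanger.

Step 12
Reactants: 18 bromo enal
Product: 21 macrocyclic allenol, via propargylchromium species 19 (not isolated), via trimethylsilyl ether 20 (not isolated)
Conditions: CrCl2 (15 mol%), 1,8-bis[(4S)-4-isopropyl-4,5-dihydro-1,3-oxazol-2-yl]-3,6-diphenyl-9H-carbazole (17 mol%), Mn powder, Me3SiCl, iPr2NEt, THF, 0.003 M (slow addition of 18), 25 °C; then K2CO3, MeOH, 0 °C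
Reagents that add atoms: none
Why: Nozaki–Hiyama–Kishi-type reaction in which the γ-substituted propargylchromium (metal on C13) adds through C7 to the aldehyde in a six-membered SE2′ transition state, closing the ten-membered ring and giving the 7-vinylidene carbinol directly; the aldehyde face (6R) is to be set by the chiral tridentate ligand on trivalent chromium (reagent control, antipodal ligand if the sense proves opposite), and the masked C1 cannot compete as an electrophile.

Step 13
Reactants: 21 macrocyclic allenol
Product: 22 13-acetoxy butenolide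
Conditions: Pd(OAc)2 (10 mol%), 1,4-benzoquinone (2 equiv), NaOAc (3 equiv), AcOH (3 equiv), CO (1 atm), MeCN, 4 Å MS, 25 °C
Reagents that add atoms: carbon monoxide, [C-]#[O+]; acetic acid, CC(O)=O
Why: Proposed new method: the C6 hydroxyl, the only free OH (O8 is silylated, O1/O10 are in the acetonide), adds to CO on divalent palladium to give an alkoxycarbonyl–palladium species, which undergoes syn-acylpalladation of the distal C11=C13 π bond at the central allene carbon, forming the C11–C12 bond and an η3-allyl complex over C7–C11–C13. Acetate then attacks the unhindered C13 terminus, which leaves C7=C11 conjugated with the lactone carbonyl and releases zerovalent palladium, reoxidised by benzoquinone. The closest known reactions are the divalent-palladium-catalysed oxidative alkoxycarbonylation of allenes to 2-(alkoxymethyl)acrylates and acylpalladation/nucleophile-capture cascades of allenes; the intramolecular, acetate-terminated version on an α-allenol is the new element. The lactone closes in a 5-exo sense with respect to the C11=C13 bond (C7=C11 ends endocyclic), which is feasible because the C6–O–C12 tether lies in the plane of that π bond. No stereocentre is created and C6 is carried through unchanged; the double-bond position is fixed by acetate attack at C13 and not at the fully substituted C7. The step needs O6 over the other oxygens (secured by protection), acyl delivery to the central carbon (inherent to acyl–metal insertion into allenes) and suppression of 5-endo oxypalladation at C13 (CO saturation and acetate buffer should favour alkoxycarbonyl formation).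

Step 14
Reactants: 22 13-acetoxy butenolide
Product: 23 C8 alcohol
Conditions: HF·pyridine, pyridine/THF, 0 → 25 °C
Reagents that add atoms: none
Why: Buffered fluoride cleaves the secondary silyl ether and should leave the acetonide, the allylic acetate and the butenolide intact.

Step 15
Reactants: 23 C8 alcohol
Product: 24 C8 methacrylate
Conditions: methacrylic anhydride, Et3N, DMAP (cat.), CH2Cl2, 0 °C
Reagents that add atoms: methacrylic anhydride, C=C(C)C(=O)OC(=O)C(C)=C
Why: DMAP-catalysed acylation of the only free hydroxyl installs the C8 ester at low temperature, which should outrun acetyl migration from O13 and deprotonation at C6.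

Step 16
Reactants: 24 C8 methacrylate
Product: 25 C1/C10 diol
Conditions: AcOH/H2O (4:1), 40 °C
Reagents that add atoms: none
Why: Acid-catalysed hydrolysis of the dioxolane frees the diol, and the esters and the electron-poor allylic acetate should tolerate aqueous acetic acid.

Step 17
Reactants: 25 C1/C10 diol
Product: 26 α-hydroxy ketone
Conditions: Dess–Martin periodinane, NaHCO3, CH2Cl2, 0 → 25 °C
Reagents that add atoms: none
Why: Dess–Martin oxidation converts the only secondary alcohol (C1) into the ketone, the tertiary C10 hydroxyl being inert, and removes the temporary C1 stereocentre.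

Step 18
Reactants: 26 α-hydroxy ketone
Product: 27 C10 acetate
Conditions: Ac2O, Sc(OTf)3 (5 mol%), MeCN, −20 °C
Reagents that add atoms: acetic anhydride, CC(=O)OC(C)=O
Why: Lewis-acid-catalysed acetylation acylates the hindered tertiary α-ketol without base, which avoids deprotonation at the acidic C6 γ-position of the butenolide.

Step 19
Reactants: 27 C10 acetate
Product: 28 glaucolide A
Conditions: mCPBA, NaHCO3, CH2Cl2, 0 °C
Reagents that add atoms: 3-chloroperbenzoic acid, OOC(=O)c1cccc(Cl)c1
Why: Prilezhaev epoxidation of the only electron-rich alkene (C4=C5; the butenolide and methacrylate alkenes are electron-poor), in which C6–H eclipses the alkene plane to avoid A(1,3) strain with C15 and the peracid attacks the peripheral face syn to the lactone oxygen, should give the threo (4R,5R) epoxide.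

**Compound list**
1 | (R)-citramalic acid, (2R)-2-hydroxy-2-methylbutanedioic acid | C[C@@](O)(CC(O)=O)C(O)=O | starting material
2 | 2-[(4R)-2,2,4-trimethyl-5-oxo-1,3-dioxolan-4-yl]acetic acid | C[C@@]1(CC(O)=O)C(=O)OC(C)(C)O1 | intermediate
3 | tert-butyldimethyl(prop-2-yn-1-yloxy)silane | C#CCO[Si](C)(C)C(C)(C)C | starting material
4 | 2-[(4R)-2,2,4-trimethyl-5-oxo-1,3-dioxolan-4-yl]acetyl chloride | C[C@@]1(CC(Cl)=O)C(=O)OC(C)(C)O1 | intermediate
5 | (5R)-5-[5-(tert-butyldimethylsilyloxy)-2-oxopent-3-yn-1-yl]-2,2,5-trimethyl-1,3-dioxolan-4-one | C[C@@]1(CC(=O)C#CCO[Si](C)(C)C(C)(C)C)C(=O)OC(C)(C)O1 | intermediate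
6 | (5R)-5-[(2S)-5-(tert-butyldimethylsilyloxy)-2-hydroxypent-3-yn-1-yl]-2,2,5-trimethyl-1,3-dioxolan-4-one | C[C@@]1(C[C@H](O)C#CCO[Si](C)(C)C(C)(C)C)C(=O)OC(C)(C)O1 | intermediate
7 | (3R,5S)-5-[3-(tert-butyldimethylsilyloxy)prop-1-yn-1-yl]-3-hydroxy-3-methyloxolan-2-one | C[C@@]1(O)C[C@@H](C#CCO[Si](C)(C)C(C)(C)C)OC1=O | intermediate
8 | (3R,5S)-8-(tert-butyldimethylsilyloxy)-3,5-dihydroxy-3-methyloct-6-yn-2-one (in equilibrium with its cyclic hemiketal) | CC(=O)[C@](C)(O)C[C@H](O)C#CCO[Si](C)(C)C(C)(C)C | intermediate
9 | (3R,5S)-5,8-bis(tert-butyldimethylsilyloxy)-3-hydroxy-3-methyloct-6-yn-2-one | CC(=O)[C@](C)(O)C[C@H](O[Si](C)(C)C(C)(C)C)C#CCO[Si](C)(C)C(C)(C)C | intermediate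
10 | 1,1-diethoxy-3-methylbut-2-ene | CCOC(OCC)C=C(C)C | starting material
11 | (2E)-4,4-diethoxy-2-methylbut-2-en-1-ol | CCOC(OCC)/C=C(C)/CO | intermediate
12 | (2E)-4-bromo-1,1-diethoxy-3-methylbut-2-ene | CCOC(OCC)/C=C(C)/CBr | intermediate
13 | lithium alkoxide of (2E,7R,9S)-9,12-bis(tert-butyldimethylsilyloxy)-1,1-diethoxy-7-hydroxy-3,7-dimethyldodec-2-en-10-yn-6-one | [Li+].CCOC(OCC)/C=C(C)/CCC(=O)[C@](C)([O-])C[C@H](O[Si](C)(C)C(C)(C)C)C#CCO[Si](C)(C)C(C)(C)C | intermediate
14 | (2E,6S,7R,9S)-9,12-bis(tert-butyldimethylsilyloxy)-1,1-diethoxy-3,7-dimethyldodec-2-en-10-yne-6,7-diol | CCOC(OCC)/C=C(C)/CC[C@H](O)[C@](C)(O)C[C@H](O[Si](C)(C)C(C)(C)C)C#CCO[Si](C)(C)C(C)(C)C | intermediate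
15 | (4S,5R)-5-[(2S)-2,5-bis(tert-butyldimethylsilyloxy)pent-3-yn-1-yl]-4-[(3E)-5,5-diethoxy-3-methylpent-3-en-1-yl]-2,2,5-trimethyl-1,3-dioxolane | CCOC(OCC)/C=C(C)/CC[C@@H]1OC(C)(C)O[C@]1(C)C[C@H](O[Si](C)(C)C(C)(C)C)C#CCO[Si](C)(C)C(C)(C)C | intermediate
16 | (2E)-5-{(4S,5R)-5-[(2S)-2-(tert-butyldimethylsilyloxy)-5-hydroxypent-3-yn-1-yl]-2,2,5-trimethyl-1,3-dioxolan-4-yl}-3-methylpent-2-enal | O=C/C=C(C)/CC[C@@H]1OC(C)(C)O[C@]1(C)C[C@H](O[Si](C)(C)C(C)(C)C)C#CCO | intermediate
17 | methanesulfonate of 16 at the propargylic hydroxyl (C13) | O=C/C=C(C)/CC[C@@H]1OC(C)(C)O[C@]1(C)C[C@H](O[Si](C)(C)C(C)(C)C)C#CCOS(C)(=O)=O | intermediate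
18 | (2E)-5-{(4S,5R)-5-[(2S)-5-bromo-2-(tert-butyldimethylsilyloxy)pent-3-yn-1-yl]-2,2,5-trimethyl-1,3-dioxolan-4-yl}-3-methylpent-2-enal | O=C/C=C(C)/CC[C@@H]1OC(C)(C)O[C@]1(C)C[C@H](O[Si](C)(C)C(C)(C)C)C#CCBr | intermediate
19 | propargylchromium dichloride derived from 18 (trivalent chromium on C13) | O=C/C=C(C)/CC[C@@H]1OC(C)(C)O[C@]1(C)C[C@H](O[Si](C)(C)C(C)(C)C)C#CC[Cr](Cl)Cl | intermediate
20 | 6-O-trimethylsilyl ether of 21 | C[Si](C)(C)O[C@@H]1/C=C(C)/CC[C@@H]2OC(C)(C)O[C@]2(C)C[C@H](O[Si](C)(C)C(C)(C)C)C1=C=C | intermediate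
21 | (1S,4E,6R,8S,10R)-8-(tert-butyldimethylsilyloxy)-1,10-(isopropylidenedioxy)-4,10-dimethyl-7-vinylidenecyclodec-4-en-6-ol (germacrane numbering) | O[C@@H]1/C=C(C)/CC[C@@H]2OC(C)(C)O[C@]2(C)C[C@H](O[Si](C)(C)C(C)(C)C)C1=C=C | intermediate
22 | (1S,4E,6R,8S,10R)-13-acetoxy-8-(tert-butyldimethylsilyloxy)-1,10-(isopropylidenedioxy)germacra-4,7(11)-dien-12,6-olide | CC(C)(C)[Si](C)(C)O[C@H]1C[C@@]2(C)OC(C)(C)O[C@H]2CC/C(C)=C/[C@H]2OC(=O)C(COC(C)=O)=C12 | intermediate
23 | (1S,4E,6R,8S,10R)-13-acetoxy-8-hydroxy-1,10-(isopropylidenedioxy)germacra-4,7(11)-dien-12,6-olide | O[C@H]1C[C@@]2(C)OC(C)(C)O[C@H]2CC/C(C)=C/[C@H]2OC(=O)C(COC(C)=O)=C12 | intermediate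
24 | (1S,4E,6R,8S,10R)-13-acetoxy-1,10-(isopropylidenedioxy)-8-(methacryloyloxy)germacra-4,7(11)-dien-12,6-olide | C=C(C)C(=O)O[C@H]1C[C@@]2(C)OC(C)(C)O[C@H]2CC/C(C)=C/[C@H]2OC(=O)C(COC(C)=O)=C12 | intermediate
25 | (1S,4E,6R,8S,10R)-13-acetoxy-1,10-dihydroxy-8-(methacryloyloxy)germacra-4,7(11)-dien-12,6-olide | C=C(C)C(=O)O[C@H]1C[C@@](C)(O)[C@@H](O)CC/C(C)=C/[C@H]2OC(=O)C(COC(C)=O)=C12 | intermediate
26 | (4E,6R,8S,10R)-13-acetoxy-10-hydroxy-8-(methacryloyloxy)-1-oxogermacra-4,7(11)-dien-12,6-olide | C=C(C)C(=O)O[C@H]1C[C@@](C)(O)C(=O)CC/C(C)=C/[C@H]2OC(=O)C(COC(C)=O)=C12 | intermediate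
27 | (4E,6R,8S,10R)-10,13-diacetoxy-8-(methacryloyloxy)-1-oxogermacra-4,7(11)-dien-12,6-olide | C=C(C)C(=O)O[C@H]1C[C@@](C)(OC(C)=O)C(=O)CC/C(C)=C/[C@H]2OC(=O)C(COC(C)=O)=C12 | intermediate
28 | glaucolide A, (4R,5R,6S,8S,10R)-10,13-diacetoxy-4,5-epoxy-8-(methacryloyloxy)-1-oxogermacr-7(11)-en-12,6-olide | C=C(C)C(=O)O[C@H]1C[C@@](C)(OC(C)=O)C(=O)CC[C@@]2(C)O[C@@H]2[C@H]2OC(=O)C(COC(C)=O)=C12 | target

**Step count**
Total: 19 steps. Longest linear sequence: 17 steps (steps 1–5 and 8–19 from 1); steps 6–7 prepare the C3–C6 unit.

**Steps most likely to fail**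

Step 13. The allene may be captured by O6 in a 5-endo oxypalladation at C13 before the alkoxycarbonyl–palladium species forms, or the η3-allyl intermediate may lose a β-hydrogen instead of taking up acetate. The fallback uses known chemistry and sets out from 21. A divalent-palladium-catalysed 1,2-bromoacetoxylation of the allene (Pd(OAc)2 cat., LiBr, LiOAc, 1,4-benzoquinone, AcOH/acetone, 25 °C) places bromide on the central carbon C11 and acetate on the unhindered terminus C13, giving the 2-bromoallylic acetate F1; the isomer with bromine cis to C6 is used. A carbonylative lactonisation of this 3-bromoallylic alcohol (PdCl2(PPh3)2 cat., CO 1 atm, Et3N, THF, 50 °C; oxidative addition of zerovalent palladium into C11–Br, CO insertion, acyl capture by the C6 hydroxyl) then forms C11–C12 and O6–C12 and comes back to the route at 22.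

Step 12. The facial selectivity at the aldehyde may be poor if the ligand and the conformational bias of the ring-forming transition state are mismatched, so that the C6 epimer predominates. The fallback corrects the centre after ring closure and does not rely on the addition itself. It sets out from the 6-epimeric allenol F2, the other product of step 12 from 18. A Mitsunobu reaction (4-nitrobenzoic acid, PPh3, diisopropyl azodicarboxylate, THF, 0 °C) inverts C6 and gives the 4-nitrobenzoate F3 with the required (6R) configuration. Methanolysis (K2CO3, MeOH, 0 °C) comes back to the route at 21.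

Step 19. The facial selectivity of peracid attack on C4=C5 may be eroded if the macrocycle populates a conformer in which the lactone oxygen, and not C6–H, lies in the alkene plane. The fallback replaces substrate control by reagent control: it sets out from 27 and applies a Shi epoxidation (D-fructose-derived ketone catalyst, Oxone, NaHCO3-buffered MeCN/dimethoxymethane/water, 0 °C). The spiro transition-state model for (E)-trisubstituted alkenes predicts the (4R,5R) epoxide; the electron-poor alkenes are not touched. It comes back to the route at 28 and makes no new compound (F0).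

**Further compounds**
F1 | step 13 | (1S,4E,6R,8S,10R)-configured 2-bromo-2-[macrocyclic ylidene]ethyl acetate: 21 with C7=C11(Br)–C13H2OAc in place of the allene, bromine cis to C6, C6–OH free | O[C@@H]1/C=C(C)/CC[C@@H]2OC(C)(C)O[C@]2(C)C[C@H](O[Si](C)(C)C(C)(C)C)/C1=C(/Br)COC(C)=O
F2 | step 12 | (1S,4E,6S,8S,10R)-8-(tert-butyldimethylsilyloxy)-1,10-(isopropylidenedioxy)-4,10-dimethyl-7-vinylidenecyclodec-4-en-6-ol (6-epimer of 21) | O[C@H]1/C=C(C)/CC[C@@H]2OC(C)(C)O[C@]2(C)C[C@H](O[Si](C)(C)C(C)(C)C)C1=C=C
F3 | step 12 | 6-O-(4-nitrobenzoate) of 21, (6R) | O=C(O[C@@H]1/C=C(C)/CC[C@@H]2OC(C)(C)O[C@]2(C)C[C@H](O[Si](C)(C)C(C)(C)C)C1=C=C)c1ccc(cc1)[N+](=O)[O-]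
F0 | step 19 | none | none
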